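**Plan**

1. Retrosynthesis first removes the C3=CHPh bond (aldol condensation with benzaldehyde) and the C5 ketone oxygen (hydration of an aryl alkyne); the lactone carbon C2 is traced back to an allyl group on C3a that is cleaved and oxidised onto the free O1.
2. The benzene ring is then cut at C7a–C3a, C4–C5 and C7–C7a into a squarate-derived 4-siloxy-2-alkynylcyclobutenone (C5, C6, C7, C7a) and 1-methoxypent-4-en-1-yne (C3a, C4, the methoxy group, the allyl group).
3. Enabling feature (benzofuran-2(3H)-one numbering): the methyl ether O4 and the lactone oxygen O1 on C7a are meta with C3a between them, which is the resorcinol monoether pattern a vinylketene and a methoxyalkyne generate; C5, O6 and O7 are the alkynylated carbon, the ester oxygen and the reduced carbonyl of a squarate.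
4. Forward: squarate → alkynylcyclobutenedione → 4-siloxycyclobutenone; the benzannulation forms the hexasubstituted benzene ring; the lactone ring follows (allyl cleavage, lactol oxidation), then alkyne hydration, benzylidenation and removal of the silyl and isopropyl groups.
5. Stereochemistry: the only element in the target is the Z benzylidene alkene, set under thermodynamic control in the condensation; the racemic cyclobutenone centre disappears on aromatisation.

Key step: step 5

Remark: the benzylidene double bond of the target is Z (phenyl on the side of the lactone carbonyl, C3a on the other side). It is assumed to be the thermodynamically favoured geometry, because the E isomer would press the phenyl ring against the C4 methoxy group.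

**Route**

Step 1
Reactants: 1 diisopropyl squarate (3,4-diisopropoxycyclobut-3-ene-1,2-dione); 2 3-phenyl-1-propyne
Product: 5 3-isopropoxy-4-(3-phenylprop-1-ynyl)cyclobut-3-ene-1,2-dione, via lithium acetylide 3 (not isolated), via lithium alkoxide adduct 4 (not isolated)
Conditions: 2, n-BuLi, THF, −78 °C; add to 1, THF, −78 °C; (CF3CO)2O, −78 °C; then H2O
Reagents that add atoms: water, O
Why: 1,2-addition of a lithium acetylide to one squarate carbonyl, followed by trifluoroacetylation and hydrolytic 1,3-transposition with loss of isopropanol, is the standard squarate-to-cyclobutenedione sequence; one equivalent of base at −78 °C removes only the acetylenic proton and leaves the propargylic benzylic CH2 alone.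

Step 2
Reactants: 5 3-isopropoxy-4-(3-phenylprop-1-ynyl)cyclobut-3-ene-1,2-dione
Product: 6 rac-4-hydroxy-3-isopropoxy-2-(3-phenylprop-1-ynyl)cyclobut-2-en-1-one
Conditions: LiAlH(OtBu)3, THF, −78 °C; then H2O
Reagents that add atoms: none
Why: regioselective 1,2-reduction of a cyclobutenedione, in which the bulky hydride should attack the ketone-like carbonyl next to the isopropoxy-bearing carbon and spare the vinylogous ester carbonyl next to the alkynyl carbon; the new carbinol centre forms as a racemate and is erased in step 5.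

Step 3
Reactants: 6 rac-4-hydroxy-3-isopropoxy-2-(3-phenylprop-1-ynyl)cyclobut-2-en-1-one
Product: 7 rac-4-(tert-butyldimethylsilyloxy)-3-isopropoxy-2-(3-phenylprop-1-ynyl)cyclobut-2-en-1-one
Conditions: TBSCl, imidazole, DMF, 0 °C → rt
Reagents that add atoms: tert-butyldimethylsilyl chloride, CC(C)(C)[Si](C)(C)Cl
Why: standard silylation of a secondary alcohol, which prevents the later vinylketene from collapsing to a butenolide through a free hydroxyl and supplies the donor substituent that rotates outward on ring opening.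

Step 4
Reactants: 8 chloroacetaldehyde dimethyl acetal; 9 allyl bromide
Product: 11 1-methoxypent-4-en-1-yne, via sodium methoxyacetylide 10 (not isolated)
Conditions: NaNH2 (3.0 equiv), liq. NH3, −33 °C; then 9, −33 °C → rt
Reagents that add atoms: none
Why: threefold amide-induced elimination and deprotonation of the chloroacetal is the classical entry to a sodium alkoxyacetylide, which should be alkylated at carbon by the reactive allylic bromide (SN2); exactly three equivalents of amide are used so that no base strong enough to isomerise the skipped enyne remains.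

Step 5
Reactants: 7 rac-4-(tert-butyldimethylsilyloxy)-3-isopropoxy-2-(3-phenylprop-1-ynyl)cyclobut-2-en-1-one; 11 1-methoxypent-4-en-1-yne
Product: 16 2-allyl-6-(tert-butyldimethylsilyloxy)-5-isopropoxy-3-methoxy-4-(3-phenylprop-1-ynyl)phenol, via vinylketene 12 (not isolated), via vinylcyclobutenone 13 (not isolated), via dienylketene 14 (not isolated), via cyclohexadienone 15 (not isolated)
Conditions: 11 (2 equiv), toluene, 80 → 110 °C, sealed tube, argon
Reagents that add atoms: none
Why: On heating, 7 should undergo conrotatory 4π ring opening with the siloxy donor turning outward to give vinylketene 12, whose ketene C=C then takes up ynol ether 11 in a polar [2+2] cycloaddition that closes the four-membered ring of 13 by joining the nucleophilic, allyl-bearing alkyne carbon to the ketene carbonyl carbon (C7a–C3a) and the methoxy-bearing carbon to the alkynyl-substituted ketene carbon (C4–C5). A second 4π opening of 13 gives dienylketene 14, whose thermal disrotatory 6π electrocyclisation bonds the ketene carbon to the CH(OTBS) terminus (C7a–C7) and closes the six-membered carbocycle as dienone 15, which tautomerises to phenol 16. The closest known reaction is the Danheiser benzannulation of cyclobutenones with alkoxy- and siloxyalkynes, here applied to a 3,4-dioxygenated 2-alkynylcyclobutenone that has not been used as the partner before. No stereocentre is carried forward, since the racemic centre of 7, the quaternary centre of 13 and the sp3 carbon of 15 all end as arene carbons. Two selectivities are needed: the orientation of the [2+2] step, which the polarisation of the ynol ether fixes so that the allyl group lands between the new hydroxyl and the methoxy group, and opening of 13 with the vinyl rather than the alkynyl arm turned toward the ketene, which is secured because this opening is reversible and only the vinyl-inward isomer has the fast 6π exit, whereas diradical closure of an enynylketene is slower. The ketene carbonyl becomes the only free hydroxyl (the future lactone oxygen O1), the ynol ether delivers the C4 methyl ether without a protecting-group step, and the rod-shaped alkynyl substituent adds little bulk at the carbon that turns quaternary in the cycloaddition.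

Step 6
Reactants: 16 2-allyl-6-(tert-butyldimethylsilyloxy)-5-isopropoxy-3-methoxy-4-(3-phenylprop-1-ynyl)phenol
Product: 19 rac-7-(tert-butyldimethylsilyloxy)-6-isopropoxy-4-methoxy-5-(3-phenylprop-1-ynyl)-2,3-dihydrobenzofuran-2-ol, via vicinal diol 17 (not isolated), via arylacetaldehyde 18 (not isolated)
Conditions: OsO4 (cat.), NMO, acetone/H2O, rt; then NaIO4 (1.2 equiv), pH 7 buffer, 0 °C
Reagents that add atoms: osmium tetroxide (oxygen carrier), O=[Os](=O)(=O)=O; N-methylmorpholine N-oxide (terminal oxygen source), C[N+]1([O-])CCOCC1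
Why: Upjohn dihydroxylation should touch only the terminal alkene (internal alkyne and arene are inert to OsO4 here), and a brief cold periodate glycol cleavage gives the arylacetaldehyde, which the ortho hydroxyl captures as the five-membered lactol; the hemiacetal centre forms as a racemate and is removed in step 7.

Step 7
Reactants: 19 rac-7-(tert-butyldimethylsilyloxy)-6-isopropoxy-4-methoxy-5-(3-phenylprop-1-ynyl)-2,3-dihydrobenzofuran-2-ol
Product: 20 7-(tert-butyldimethylsilyloxy)-6-isopropoxy-4-methoxy-5-(3-phenylprop-1-ynyl)benzofuran-2(3H)-one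
Conditions: nPr4N[RuO4] (cat.), NMO, 4 Å MS, CH2Cl2, rt
Reagents that add atoms: none
Why: Ley–Griffith oxidation of a lactol to the lactone under neutral, anhydrous conditions, which should neither dehydrate the lactol to a benzofuran nor affect the alkyne, the silyl ether or the aryl ethers.

Step 8
Reactants: 20 7-(tert-butyldimethylsilyloxy)-6-isopropoxy-4-methoxy-5-(3-phenylprop-1-ynyl)benzofuran-2(3H)-one
Product: 21 7-(tert-butyldimethylsilyloxy)-6-isopropoxy-4-methoxy-5-(3-phenylpropanoyl)benzofuran-2(3H)-one
Conditions: CF3CO2H, H2O (3 equiv), CH2Cl2, 0 °C → rt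
Reagents that add atoms: water, O
Why: Brønsted acid-mediated Markovnikov hydration, in which protonation at the benzyl-bearing alkyne carbon gives a vinyl cation conjugated with the 2,6-dialkoxyaryl ring so that oxygen enters at the ring-bound carbon; a proton acid is chosen over a π-acidic metal to avoid 5-endo attack of the flanking ether oxygens on the activated alkyne.

Step 9
Reactants: 21 7-(tert-butyldimethylsilyloxy)-6-isopropoxy-4-methoxy-5-(3-phenylpropanoyl)benzofuran-2(3H)-one; 22 benzaldehyde
Product: 23 (Z)-3-benzylidene-7-(tert-butyldimethylsilyloxy)-6-isopropoxy-4-methoxy-5-(3-phenylpropanoyl)benzofuran-2(3H)-one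
Conditions: Et3N (cat.), toluene, 4 Å MS, 60 °C, argon
Reagents that add atoms: none
Why: Knoevenagel-type aldol condensation at the C3 methylene, whose enolate is an aromatic benzofuran-2-olate and therefore far more acidic than the ketone methylene, with a tertiary amine that cannot acylate on the aryl lactone; the reversible addition–elimination should settle on the Z alkene, in which the phenyl ring lies beside the lactone carbonyl and away from the C4 methoxy group.

Step 10
Reactants: 23 (Z)-3-benzylidene-7-(tert-butyldimethylsilyloxy)-6-isopropoxy-4-methoxy-5-(3-phenylpropanoyl)benzofuran-2(3H)-one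
Product: 24 (Z)-3-benzylidene-7-hydroxy-6-isopropoxy-4-methoxy-5-(3-phenylpropanoyl)benzofuran-2(3H)-one
Conditions: HF·pyridine, THF, 0 °C → rt
Reagents that add atoms: none
Why: fluoride cleavage of an aryl silyl ether under acidic buffering, which should leave the base-sensitive benzylidene aryl lactone and both alkyl aryl ethers untouched.

Step 11
Reactants: 24 (Z)-3-benzylidene-7-hydroxy-6-isopropoxy-4-methoxy-5-(3-phenylpropanoyl)benzofuran-2(3H)-one
Product: 25 (Z)-3-benzylidene-6,7-dihydroxy-4-methoxy-5-(3-phenylpropanoyl)benzofuran-2(3H)-one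
Conditions: BCl3, CH2Cl2, −78 → −20 °C; then H2O
Reagents that add atoms: none
Why: Lewis acid dealkylation selective for the secondary isopropyl ether, which ionises at low temperature while the methyl ether would need a slower SN2 cleavage; the free C7 hydroxyl binds boron and delivers it to the neighbouring O6, and the resulting five-membered catechol borate hydrolyses on work-up.

**Compound list**

1 | diisopropyl squarate (3,4-diisopropoxycyclobut-3-ene-1,2-dione) | CC(C)OC1=C(OC(C)C)C(=O)C1=O | starting material
2 | 3-phenyl-1-propyne | C#CCc1ccccc1 | starting material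
3 | lithium 3-phenylprop-1-yn-1-ide | [Li+].[C-]#CCc1ccccc1 | intermediate
4 | lithium 2,3-diisopropoxy-4-oxo-1-(3-phenylprop-1-ynyl)cyclobut-2-en-1-olate (racemic) | CC(C)OC1=C(OC(C)C)C([O-])(C#CCc2ccccc2)C1=O.[Li+] | intermediate
5 | 3-isopropoxy-4-(3-phenylprop-1-ynyl)cyclobut-3-ene-1,2-dione | CC(C)OC1=C(C#CCc2ccccc2)C(=O)C1=O | intermediate
6 | rac-4-hydroxy-3-isopropoxy-2-(3-phenylprop-1-ynyl)cyclobut-2-en-1-one | CC(C)OC1=C(C#CCc2ccccc2)C(=O)C1O | intermediate
7 | rac-4-(tert-butyldimethylsilyloxy)-3-isopropoxy-2-(3-phenylprop-1-ynyl)cyclobut-2-en-1-one | CC(C)OC1=C(C#CCc2ccccc2)C(=O)C1O[Si](C)(C)C(C)(C)C | intermediate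
8 | chloroacetaldehyde dimethyl acetal (2-chloro-1,1-dimethoxyethane) | COC(CCl)OC | starting material
9 | allyl bromide | C=CCBr | starting material
10 | sodium methoxyacetylide (sodium 2-methoxyethyn-1-ide) | [Na+].[C-]#COC | intermediate
11 | 1-methoxypent-4-en-1-yne | COC#CCC=C | intermediate
12 | vinylketene: (3Z)-4-(tert-butyldimethylsilyloxy)-3-isopropoxy-2-(3-phenylprop-1-ynyl)buta-1,3-dien-1-one | O=C=C(C#CCc1ccccc1)/C(OC(C)C)=C/O[Si](C)(C)C(C)(C)C | intermediate
13 | vinylcyclobutenone: rac-2-allyl-4-[(Z)-2-(tert-butyldimethylsilyloxy)-1-isopropoxyethenyl]-3-methoxy-4-(3-phenylprop-1-ynyl)cyclobut-2-en-1-one | O=C1C(CC=C)=C(OC)C1(C#CCc2ccccc2)/C(OC(C)C)=C/O[Si](C)(C)C(C)(C)C | intermediate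
14 | dienylketene: (3E,5Z)-2-allyl-6-(tert-butyldimethylsilyloxy)-5-isopropoxy-3-methoxy-4-(3-phenylprop-1-ynyl)hexa-1,3,5-trien-1-one | O=C=C(CC=C)/C(OC)=C(C#CCc1ccccc1)\C(OC(C)C)=C\O[Si](C)(C)C(C)(C)C | intermediate
15 | cyclohexadienone: rac-2-allyl-6-(tert-butyldimethylsilyloxy)-5-isopropoxy-3-methoxy-4-(3-phenylprop-1-ynyl)cyclohexa-2,4-dien-1-one | O=C1C(CC=C)=C(OC)C(C#CCc2ccccc2)=C(OC(C)C)C1O[Si](C)(C)C(C)(C)C | intermediate
16 | 2-allyl-6-(tert-butyldimethylsilyloxy)-5-isopropoxy-3-methoxy-4-(3-phenylprop-1-ynyl)phenol | C=CCc1c(O)c(O[Si](C)(C)C(C)(C)C)c(OC(C)C)c(C#CCc2ccccc2)c1OC | intermediate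
17 | rac-3-[3-(tert-butyldimethylsilyloxy)-2-hydroxy-4-isopropoxy-6-methoxy-5-(3-phenylprop-1-ynyl)phenyl]propane-1,2-diol | OCC(O)Cc1c(O)c(O[Si](C)(C)C(C)(C)C)c(OC(C)C)c(C#CCc2ccccc2)c1OC | intermediate
18 | 2-[3-(tert-butyldimethylsilyloxy)-2-hydroxy-4-isopropoxy-6-methoxy-5-(3-phenylprop-1-ynyl)phenyl]acetaldehyde | O=CCc1c(O)c(O[Si](C)(C)C(C)(C)C)c(OC(C)C)c(C#CCc2ccccc2)c1OC | intermediate
19 | rac-7-(tert-butyldimethylsilyloxy)-6-isopropoxy-4-methoxy-5-(3-phenylprop-1-ynyl)-2,3-dihydrobenzofuran-2-ol | OC1Cc2c(OC)c(C#CCc3ccccc3)c(OC(C)C)c(O[Si](C)(C)C(C)(C)C)c2O1 | intermediate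
20 | 7-(tert-butyldimethylsilyloxy)-6-isopropoxy-4-methoxy-5-(3-phenylprop-1-ynyl)benzofuran-2(3H)-one | O=C1Cc2c(OC)c(C#CCc3ccccc3)c(OC(C)C)c(O[Si](C)(C)C(C)(C)C)c2O1 | intermediate
21 | 7-(tert-butyldimethylsilyloxy)-6-isopropoxy-4-methoxy-5-(3-phenylpropanoyl)benzofuran-2(3H)-one | O=C1Cc2c(OC)c(C(=O)CCc3ccccc3)c(OC(C)C)c(O[Si](C)(C)C(C)(C)C)c2O1 | intermediate
22 | benzaldehyde | O=Cc1ccccc1 | starting material
23 | (Z)-3-benzylidene-7-(tert-butyldimethylsilyloxy)-6-isopropoxy-4-methoxy-5-(3-phenylpropanoyl)benzofuran-2(3H)-one | COc1c(C(=O)CCc2ccccc2)c(OC(C)C)c(O[Si](C)(C)C(C)(C)C)c2c1/C(=C/c1ccccc1)C(=O)O2 | intermediate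
24 | (Z)-3-benzylidene-7-hydroxy-6-isopropoxy-4-methoxy-5-(3-phenylpropanoyl)benzofuran-2(3H)-one | COc1c(C(=O)CCc2ccccc2)c(OC(C)C)c(O)c2c1/C(=C/c1ccccc1)C(=O)O2 | intermediate
25 | (Z)-3-benzylidene-6,7-dihydroxy-4-methoxy-5-(3-phenylpropanoyl)benzofuran-2(3H)-one | COc1c(C(=O)CCc2ccccc2)c(O)c(O)c2c1/C(=C/c1ccccc1)C(=O)O2 | target

**Step count and risks**

Total step count: 11. Longest linear sequence: 10 steps (steps 1–3 and 5–11); step 4 is the one-step side branch.

Steps most likely to fail:

Step 5. The cycloaddition at the alkynyl-substituted ketene carbon may be too slow to compete with ketene oligomerisation, or adduct 13 may open with the alkynyl arm inward and drain into diradical cyclisation. The fallback takes the alkynyl group out of the benzannulation and sets out from squarate 1. Reduction with LiAlH(OtBu)3 gives rac-4-hydroxy-2,3-diisopropoxycyclobut-2-en-1-one F1, and acid (HCl, CH2Cl2) converts it into 3-isopropoxycyclobut-3-ene-1,2-dione F2. A second LiAlH(OtBu)3 reduction at the carbonyl next to the isopropoxy carbon gives rac-4-hydroxy-3-isopropoxycyclobut-2-en-1-one F3, and TBSCl/imidazole gives rac-4-(tert-butyldimethylsilyloxy)-3-isopropoxycyclobut-2-en-1-one F4. Heating F4 with alkyne 11 is then a benzannulation of a 2-unsubstituted cyclobutenone, the best documented substitution type, with a tertiary instead of a quaternary cycloaddition centre. It should pass through vinylketene F5, cyclobutenone adduct F6, dienylketene F7 and cyclohexadienone F8 to 2-allyl-6-(tert-butyldimethylsilyloxy)-5-isopropoxy-3-methoxyphenol F9, whose only free ring position is para to the hydroxyl. Iodination there (I2, morpholine, which spares the allyl group) gives 2-allyl-6-(tert-butyldimethylsilyloxy)-4-iodo-5-isopropoxy-3-methoxyphenol F10. Sonogashira coupling of F10 with alkyne 2 (PdCl2(PPh3)2, CuI, Et3N, THF) comes back to the route at phenol 16.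

Step 6. Periodate may over-oxidise the free, very electron-rich phenol (quinone formation with loss of the neighbouring silyl ether) faster than it cleaves the glycol. The fallback caps the phenol before any oxidant is used and carries the side chain to the acid; it sets out from phenol 16. Boc2O/DMAP gives 2-allyl-6-(tert-butyldimethylsilyloxy)-5-isopropoxy-3-methoxy-4-(3-phenylprop-1-ynyl)phenyl tert-butyl carbonate F11. OsO4/NMO gives diol F12, NaIO4 cleaves it to arylacetaldehyde F13, and Pinnick oxidation (NaClO2, NaH2PO4, 2-methyl-2-butene) gives arylacetic acid F14. CF3CO2H/H2O in CH2Cl2 then removes the carbonate to give hydroxy acid F15, which lactonises under the same acid to lactone 20 and is hydrated there as in step 8. The sequence comes back to the route at ketone 21 and also bypasses the lactol oxidation of step 7.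

Step 9. Base-mediated autoxidation or opening of the aryl lactone, competing aldol chemistry at the ketone methylene, or a slow reversible condensation beside the crowded C4 methoxy group may leave low conversion or E/Z mixtures. The fallback replaces the catalytic condensation by a stoichiometric aldol addition and a separate elimination; it sets out from ketone 21. LiN(SiMe3)2 (1 equiv, THF, −78 °C) should deprotonate only the far more acidic lactone position to give lithium 7-(tert-butyldimethylsilyloxy)-6-isopropoxy-4-methoxy-5-(3-phenylpropanoyl)benzofuran-2-olate F16. Benzaldehyde 22 and a cold acidic quench then give 3-[hydroxy(phenyl)methyl]-7-(tert-butyldimethylsilyloxy)-6-isopropoxy-4-methoxy-5-(3-phenylpropanoyl)benzofuran-2(3H)-one F17 as a diastereomer mixture. MeSO2Cl/Et3N converts it into mesylate F18, which should eliminate in the same flask (E1cB) with the Z alkene favoured for the same steric reason. The sequence comes back to the route at benzylidene lactone 23.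

Further compounds
F1 | step 5 | rac-4-hydroxy-2,3-diisopropoxycyclobut-2-en-1-one | CC(C)OC1=C(OC(C)C)C(O)C1=O
F2 | step 5 | 3-isopropoxycyclobut-3-ene-1,2-dione | CC(C)OC1=CC(=O)C1=O
F3 | step 5 | rac-4-hydroxy-3-isopropoxycyclobut-2-en-1-one | CC(C)OC1=CC(=O)C1O
F4 | step 5 | rac-4-(tert-butyldimethylsilyloxy)-3-isopropoxycyclobut-2-en-1-one | CC(C)OC1=CC(=O)C1O[Si](C)(C)C(C)(C)C
F5 | step 5 | vinylketene: (3Z)-4-(tert-butyldimethylsilyloxy)-3-isopropoxybuta-1,3-dien-1-one | O=C=C/C(OC(C)C)=C/O[Si](C)(C)C(C)(C)C
F6 | step 5 | cyclobutenone adduct: rac-2-allyl-4-[(Z)-2-(tert-butyldimethylsilyloxy)-1-isopropoxyethenyl]-3-methoxycyclobut-2-en-1-one | O=C1C(CC=C)=C(OC)C1/C(OC(C)C)=C/O[Si](C)(C)C(C)(C)C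
F7 | step 5 | dienylketene: (3E,5Z)-2-allyl-6-(tert-butyldimethylsilyloxy)-5-isopropoxy-3-methoxyhexa-1,3,5-trien-1-one | O=C=C(CC=C)/C(OC)=C\C(OC(C)C)=C\O[Si](C)(C)C(C)(C)C
F8 | step 5 | cyclohexadienone: rac-2-allyl-6-(tert-butyldimethylsilyloxy)-5-isopropoxy-3-methoxycyclohexa-2,4-dien-1-one | O=C1C(CC=C)=C(OC)C=C(OC(C)C)C1O[Si](C)(C)C(C)(C)C
F9 | step 5 | 2-allyl-6-(tert-butyldimethylsilyloxy)-5-isopropoxy-3-methoxyphenol | C=CCc1c(O)c(O[Si](C)(C)C(C)(C)C)c(OC(C)C)cc1OC
F10 | step 5 | 2-allyl-6-(tert-butyldimethylsilyloxy)-4-iodo-5-isopropoxy-3-methoxyphenol | C=CCc1c(O)c(O[Si](C)(C)C(C)(C)C)c(OC(C)C)c(I)c1OC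
F11 | step 6 | 2-allyl-6-(tert-butyldimethylsilyloxy)-5-isopropoxy-3-methoxy-4-(3-phenylprop-1-ynyl)phenyl tert-butyl carbonate | C=CCc1c(OC(=O)OC(C)(C)C)c(O[Si](C)(C)C(C)(C)C)c(OC(C)C)c(C#CCc2ccccc2)c1OC
F12 | step 6 | rac-2-(2,3-dihydroxypropyl)-6-(tert-butyldimethylsilyloxy)-5-isopropoxy-3-methoxy-4-(3-phenylprop-1-ynyl)phenyl tert-butyl carbonate | OCC(O)Cc1c(OC(=O)OC(C)(C)C)c(O[Si](C)(C)C(C)(C)C)c(OC(C)C)c(C#CCc2ccccc2)c1OC
F13 | step 6 | 6-(tert-butyldimethylsilyloxy)-5-isopropoxy-3-methoxy-2-(2-oxoethyl)-4-(3-phenylprop-1-ynyl)phenyl tert-butyl carbonate | O=CCc1c(OC(=O)OC(C)(C)C)c(O[Si](C)(C)C(C)(C)C)c(OC(C)C)c(C#CCc2ccccc2)c1OC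
F14 | step 6 | 2-[2-(tert-butoxycarbonyloxy)-3-(tert-butyldimethylsilyloxy)-4-isopropoxy-6-methoxy-5-(3-phenylprop-1-ynyl)phenyl]acetic acid | OC(=O)Cc1c(OC(=O)OC(C)(C)C)c(O[Si](C)(C)C(C)(C)C)c(OC(C)C)c(C#CCc2ccccc2)c1OC
F15 | step 6 | 2-[3-(tert-butyldimethylsilyloxy)-2-hydroxy-4-isopropoxy-6-methoxy-5-(3-phenylprop-1-ynyl)phenyl]acetic acid | OC(=O)Cc1c(O)c(O[Si](C)(C)C(C)(C)C)c(OC(C)C)c(C#CCc2ccccc2)c1OC
F16 | step 9 | lithium 7-(tert-butyldimethylsilyloxy)-6-isopropoxy-4-methoxy-5-(3-phenylpropanoyl)benzofuran-2-olate | [Li+].[O-]c1cc2c(OC)c(C(=O)CCc3ccccc3)c(OC(C)C)c(O[Si](C)(C)C(C)(C)C)c2o1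
F17 | step 9 | 3-[hydroxy(phenyl)methyl]-7-(tert-butyldimethylsilyloxy)-6-isopropoxy-4-methoxy-5-(3-phenylpropanoyl)benzofuran-2(3H)-one (diastereomer mixture) | O=C1Oc2c(O[Si](C)(C)C(C)(C)C)c(OC(C)C)c(C(=O)CCc3ccccc3)c(OC)c2C1C(O)c1ccccc1
F18 | step 9 | [7-(tert-butyldimethylsilyloxy)-6-isopropoxy-4-methoxy-2-oxo-5-(3-phenylpropanoyl)-2,3-dihydrobenzofuran-3-yl](phenyl)methyl methanesulfonate (diastereomer mixture) | O=C1Oc2c(O[Si](C)(C)C(C)(C)C)c(OC(C)C)c(C(=O)CCc3ccccc3)c(OC)c2C1C(OS(C)(=O)=O)c1ccccc1
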